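The readings were computed with constants of no real substance; noise was put on by code.

Left long enough, a flask can hold no more product than the substrate charged, so the ceiling is 100 percent, and I asked how fast that end is approached.

| setting | summer | winter | autumn | Saturday's | Tuesday's | Friday's |
|---|---|---|---|---|---|---|
| substrate | 3 M | 3 M | 3 M | 3.0 M | 3.0 M | 3.0 M |
| gas | 110 mM (held) | 110 mM (held) | 110 mM (held) | 110 mM (held) | 110 mM (held) | 110 mM (held) |
| free catalyst | 0.54 mol% | 1.2 mol% | 0.8 mol% | 0.8 mol% | 0.8 mol% | 0.8 mol% |
| impurity | 5.3 mM | 5.3 mM | 2.6 mM | 5.3 mM | 5.3 mM | 5.3 mM |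
| temperature | 100 °C | 122 °C | 100 °C | 90 °C | 130 °C | 110 °C |
| remark | run made earlier | run made earlier | run made earlier |  |  |  |
| time |  |  |  | 10 min | 10 min | 10 min |

| summer: time / min | summer: product / % | winter: time / min | winter: product / % | autumn: time / min | autumn: product / % |
|---|---|---|---|---|---|
| 0.667 | 0.1 | 0.667 | 3.6 | 0.667 | 0 |
| 1.33 | 0 | 1.33 | 10.6 | 1.33 | 0.6 |
| 3.00 | 0.3 | 2.00 | 17.8 | 3.00 | 2.5 |
| 8.00 | 3.6 | 2.50 | 23.0 | 8.00 | 9.7 |

(scatter of a reading: 0.3 percentage points)

- at the start none of the gas is in solution

1. the flask that comes out highest in amount of product, in percent of the substrate charged, or "all alike" when all lie within 1.5 percentage points (Saturday's / Tuesday's / Friday's / all alike)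
2. product at the end, in percent of the substrate charged, Saturday's
3. product at the end, in percent of the substrate charged, Tuesday's
4. product at the end, in percent of the substrate charged, Friday's

1. I assumed that the impurity removes catalyst one for one. The working catalyst w is then the catalyst charged minus the impurity: 21.4 mM in autumn's run, 10.9 mM in summer's, 30.7 mM in winter's, and 18.7 mM in each new flask.

2. At the slope of its last two readings, autumn's run would reach the whole charge in 69.4 min. I call that time the fill time τ. Summer's τ is 152 min, and winter's straight, zero-order-looking stretch gives 9.44 min.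

3. Summer's τ is 2.19 times autumn's, while its w is smaller by a factor of 1.96, so I let τ vary as one over w. With w allowed for, winter's run against autumn's then reads as τ halving every 9.33 K of heating.

4. With no lag, product at time t is t/τ, and I took that as a rough ceiling. For a rough floor I took off summer's lag, read as 2.55 min, which is longer than the other runs'.

- Saturday's: τ is 167 min, so the ceiling is 5.98%. Saturday's runs colder than summer's, so I kept its floor at zero.
- Friday's: τ is 37.8 min, which gives 19.7% to 26.5%.
- Tuesday's: τ is 8.55 min, which gives a floor of 87.2%, with the whole charge of 100 percent as its ceiling.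

5. The forecast named Tuesday's, with 3.5% for Saturday's, 24% for Friday's and 85% for Tuesday's, noting that “gas-transfer limits, depletion or catalyst death are possible”. Its Saturday's and Friday's values lie inside my brackets, and its Tuesday's value lies lower than my floor.

Tuesday's came out highest, at 81.2%, against 27.1% for Friday's and 3.78% for Saturday's.

    substrate + free catalyst ⇌ free catalyst + open intermediate (K = 1.20, k = 0.170 L mol⁻¹ s⁻¹, Ea = 75.0 kJ mol⁻¹, ΔH = 14.0 kJ mol⁻¹)
    free catalyst + open intermediate ⇌ catalyst intermediate (K = 0.380 L mol⁻¹, k = 7.90 L mol⁻¹ s⁻¹, Ea = 51.0 kJ mol⁻¹, ΔH = 40.0 kJ mol⁻¹)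
    coupling partner + catalyst intermediate → free catalyst + product (k = 2.90 L mol⁻¹ s⁻¹, Ea = 57.0 kJ mol⁻¹)
    free catalyst + impurity → spent catalyst (k = 980 L mol⁻¹ s⁻¹, Ea = 43.0 kJ mol⁻¹)
    gas ⇌ coupling partner, rate k5*(csat - [coupling partner]) (kL = 1.50 s⁻¹)
    (constants at 110 °C)

Friday's stood 0.60 percentage points over my ceiling and Tuesday's 6 points under my floor. Although Tuesday's τ of 8.55 min is shorter than its 10 min, that flask still held 10.2% substrate and 8.53% open intermediate at 10.0 min. For a repeat of Saturday's at 115 °C, τ comes to 26.1 min, so t/τ is 38.3%, and that flask gave 38.7%.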